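**Retrosynthetic overview**
1. Feature: in ring B, the ketone carbon C1 and C4 (the carbon bearing pyrone carbon C6') stand 1,4 to each other. A temporary C1–C6' bond folds ring B into a benzonorbornen-9-one whose single-atom bridge C9 is the future C6'.
2. The pyrone comes from a C6' ketone plus a dioxinone (aldol, oxidation, acylketene closure). The C8–OH comes from C8–H, oxygenated under direction of the C1 alcohol. C1–OH and C4–CO2Me come from a bridged lactone, made by a Baeyer–Villiger cut of the C1–C9 bond.
3. The bridge ketone comes from ozonolysis of a C9 isopropylidene. The C3 carbinol comes from exo addition of PhLi to a C3 ketone. That ketone comes from enantioselective hydroboration of the meso alkene made from benzyne and 6,6-dimethylfulvene.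
4. Ring order: ring A is bought. Ring B and the bridge arise together (step 1). The lactone ring is made by ring enlargement (step 6) and opened (step 7). A temporary oxasilole (step 8) delivers the C8 oxygen. The pyrone is closed last (step 16).

Key step: step 6

Remarks
- a) Numbering: target numbering is kept for all intermediates (ring B = C1–C4, ring A = C4a–C8a, C9 = bridge carbon = later C6'). CIP descriptors refer to this numbering.
- b) Protection of C3: the C3 oxygen is carried as its triethylsilyl ether from step 4 to step 17. A free hydroxyl would leave 12, 14 and 15 open to retro-aldol cleavage of C3–C4. It would also direct the C–H silylation of step 8 into the phenyl ring.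
- c) Assumption: the sense of induction in step 2 has to be assigned on alcohol 6, for example by X-ray analysis of a heavy-atom ester. (R)-DTBM-SEGPHOS is written here and is replaced by its equally available antipode if the assignment demands it.

**Step 1**
Reactants: 1 2-(trimethylsilyl)phenyl trifluoromethanesulfonate; 2 6,6-dimethylfulvene
Product: 4 meso-(1R,4S)-9-(propan-2-ylidene)-1,4-dihydro-1,4-methanonaphthalene, via benzyne 3 (not isolated)
Conditions: CsF, MeCN, rt
Reagents that add atoms: none
Why: Fluoride-triggered 1,2-elimination releases benzyne 3, which should add across the cyclopentadiene unit of the fulvene in a Diels–Alder reaction, a well-used entry to 9-alkylidenebenzonorbornadienes that forms ring B and the C9 bridge in one operation and gives a meso alkene.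

**Step 2**
Reactants: 4 meso-9-(propan-2-ylidene)-1,4-dihydro-1,4-methanonaphthalene
Product: 6 (1R,3R,4S)-9-(propan-2-ylidene)-1,2,3,4-tetrahydro-1,4-methanonaphthalen-3-exo-ol, via exo-pinacolboronate 5 (not isolated)
Conditions: CuCl (5 mol%), (R)-DTBM-SEGPHOS (6 mol%), NaOtBu (10 mol%), B2pin2, MeOH, THF, rt; then H2O2, aq. NaOH, 0 °C
Reagents that add atoms: bis(pinacolato)diboron CC1(C)OB(OC1(C)C)B1OC(C)(C)C(C)(C)O1 (boron of 5); hydrogen peroxide OO (oxygen of 6)
Why: This is an enantioselective copper-catalysed protoboration of a strained meso bicyclic alkene, in which the ligated Cu–Bpin species adds syn from the exo face to one of the two enantiotopic alkene carbons, methanol protonates the C–Cu bond and peroxide replaces boron by oxygen with retention, so that the ligand fixes the absolute configuration of bridgeheads C1 and C4 while the unstrained tetrasubstituted C9 alkene is left alone.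

**Step 3**
Reactants: 6 exo-alcohol
Product: 7 (1R,4S)-9-(propan-2-ylidene)-1,4-dihydro-1,4-methanonaphthalen-3(2H)-one
Conditions: Dess–Martin periodinane, CH2Cl2, rt
Reagents that add atoms: none
Why: Dess–Martin oxidation of a secondary alcohol under neutral conditions gives up the auxiliary C3 stereocentre, whereas C1 and C4 are bridgeheads that cannot enolise and keep the configuration fixed in step 2.

**Step 4**
Reactants: 7 C3 ketone; 8 phenyllithium
Product: 10 (1R,3S,4S)-3-exo-phenyl-9-(propan-2-ylidene)-3-endo-(triethylsilyloxy)-1,2,3,4-tetrahydro-1,4-methanonaphthalene, via lithium alkoxide 9 (not isolated)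
Conditions: PhLi, Et2O, −78 °C; then TESOTf, −78 to 0 °C
Reagents that add atoms: triethylsilyl trifluoromethanesulfonate CC[Si](CC)(CC)OS(=O)(=O)C(F)(F)F
Why: In this 1,2-addition of an organolithium to a norbornan-2-one type ketone, ring A screens the endo face and the isopropylidene group lies in the C1–C9–C4 plane and leaves the exo face open, so phenyl should enter exo (syn to C9) and oxygen end up endo, which sets C3, and the cold alkoxide is silylated at once before it can fragment.

**Step 5**
Reactants: 10 silyl ether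
Product: 12 (1S,3S,4S)-3-exo-phenyl-3-endo-(triethylsilyloxy)-1,2,3,4-tetrahydro-1,4-methanonaphthalen-9-one, via primary ozonide 11 (not isolated)
Conditions: O3, CH2Cl2/MeOH, −78 °C (indicator dye); then Me2S, −78 °C to rt
Reagents that add atoms: ozone [O-][O+]=O
Why: Ozonolysis of the electron-rich tetrasubstituted alkene with reductive work-up is the usual way from 9-isopropylidenebenzonorbornenes to the 9-ketones and should leave the arenes and the silyl ether untouched at low temperature.

**Step 6**
Reactants: 12 bridge ketone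
Product: 14 (1S,3S,4S)-3-phenyl-3-(triethylsilyloxy)-1,2,3,4-tetrahydro-1,4-(epoxymethano)naphthalen-10-one (bridge C1–O–C9(=O)–C4), via Criegee adduct 13 (not isolated)
Conditions: mCPBA, CH2Cl2, 0 °C to rt
Reagents that add atoms: 3-chloroperoxybenzoic acid O=C(OO)c1cccc(Cl)c1
Why: The peracid adds to the angle-strained C9 carbonyl from the face over ring A (the other face is covered by the exo phenyl group) to give adduct 13, in which the bridgehead antiperiplanar to the O–O bond shifts from C9 to oxygen while 3-chlorobenzoate leaves. This is the Baeyer–Villiger oxidation of a 7-norbornanone-type bridge ketone, a known ring enlargement to 2-oxabicyclo[2.2.2]octan-3-ones. The new six-membered lactone ring (C1–O–C9–C4–C4a–C8a) is closed by insertion of oxygen into the C1–C9 bond through a 1,2-shift and not by a cyclisation, and the temporary C1–C9 bond is cut in the same event while C9 stays on C4 as a carboxyl carbon. No stereocentre is created, because the shift is suprafacial, C1 keeps its configuration with the C1–O bond on the face of ring B that carries C9 and phenyl, and C3 and C4 are not touched. The step needs migration of C1 and not of C4; both are secondary benzylic bridgeheads, and the bias comes from C3, whose oxygen and phenyl substituents withdraw electron density from C4 and so raise the barrier of the shift in which C4 carries the partial positive charge. The size of this bias is not established for this substitution pattern, so the isomeric lactone must be expected as a by-product to be removed by chromatography.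

**Step 7**
Reactants: 14 bridged lactone
Product: 15 methyl (1S,3S,4S)-1-hydroxy-3-phenyl-3-(triethylsilyloxy)-1,2,3,4-tetrahydronaphthalene-4-carboxylate (C1-OH/phenyl/ester on one face)
Conditions: K2CO3 (0.2 equiv), MeOH, 0 °C; AcOH quench before concentration
Reagents that add atoms: methanol CO
Why: Base-catalysed transesterification opens the strained boat-shaped lactone without breaking a bond to a stereocentre, and although C4 becomes enolisable, the wanted epimer (ester pseudoaxial and anti to the axial silyloxy group, phenyl equatorial) is expected to be the more stable one, while short contact with a weak base should keep beta-elimination of silanolate in check.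

**Step 8**
Reactants: 15 hydroxy ester
Product: 17 peri-fused 2,2-diethylbenzoxasilole (ring C1–O–SiEt2–C8–C8a) of methyl (1S,3S,4S)-3-phenyl-3-(triethylsilyloxy)tetralin-4-carboxylate, via diethylhydrosilyl ether 16 (not isolated)
Conditions: Et2SiH2, [Ir(cod)OMe]2 (0.5 mol%), THF, rt; volatiles removed; then [Ir(cod)OMe]2 (1 mol%), 1,10-phenanthroline (2.5 mol%), norbornene, THF, 100 °C
Reagents that add atoms: diethylsilane CC[SiH2]CC
Why: Iridium-catalysed dehydrogenative silylation of the alcohol followed by hydrosilyl-directed intramolecular ortho C–H silylation, known for secondary benzylic alcohols, should close the oxasilole onto C8, the only ortho C–H of ring A, which lies next to the pseudoequatorial C1–O bond, with norbornene taking up the hydrogen.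

**Step 9**
Reactants: 17 benzoxasilole
Product: 18 methyl (1S,3S,4S)-1,8-dihydroxy-3-phenyl-3-(triethylsilyloxy)-1,2,3,4-tetrahydronaphthalene-4-carboxylate
Conditions: H2O2 (30% aq.), KHCO3, THF/MeOH, rt
Reagents that add atoms: hydrogen peroxide OO
Why: In this Tamao–Fleming oxidation, hydroperoxide adds to the alkoxy-activated silicon, the aryl group migrates from silicon to oxygen so that C8–Si becomes C8–O, and hydrolysis frees the phenol and the C1 alcohol under conditions too mild for the ester or the tertiary silyl ether.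

**Step 10**
Reactants: 18 phenol alcohol
Product: 19 methyl (1S,3S,4S)-8-(tert-butyldimethylsilyloxy)-1-hydroxy-3-phenyl-3-(triethylsilyloxy)-1,2,3,4-tetrahydronaphthalene-4-carboxylate
Conditions: TBSCl (1.05 equiv), imidazole, CH2Cl2, 0 °C
Reagents that add atoms: tert-butyldimethylsilyl chloride CC(C)(C)[Si](C)(C)Cl
Why: Under imidazole catalysis the far more acidic phenol should be silylated faster than the hindered secondary benzylic alcohol, so one equivalent of chlorosilane masks C8–OH before the iodine-based oxidations.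

**Step 11**
Reactants: 19 silylated hydroxy ester
Product: 20 (1S,3S,4R)-8-(tert-butyldimethylsilyloxy)-4-(hydroxymethyl)-3-phenyl-3-(triethylsilyloxy)-1,2,3,4-tetrahydronaphthalen-1-ol
Conditions: iBu2AlH (4 equiv), CH2Cl2, −78 to 0 °C; aq. potassium sodium tartrate
Reagents that add atoms: none
Why: Hydride reduction of the ester to the primary alcohol with an electrophilic, non-basic aluminium hydride avoids enolisation at C4 and leaves both silyl ethers in place.

**Step 12**
Reactants: 20 diol
Product: 21 (3S,4S)-8-(tert-butyldimethylsilyloxy)-1-oxo-3-phenyl-3-(triethylsilyloxy)-1,2,3,4-tetrahydronaphthalene-4-carbaldehyde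
Conditions: IBX (3 equiv), DMSO/THF, rt; used without chromatography
Reagents that add atoms: none
Why: IBX oxidises both alcohols in a neutral medium but does not carry lactols on to lactones at room temperature, so any bridged lactol or hemiketal formed reversibly between C1 and the C4 side chain should drain through its open form to the keto aldehyde, and no base is present to trigger beta-elimination.

**Step 13**
Reactants: 22 2,2,6-trimethyl-4H-1,3-dioxin-4-one
Product: 24 [(2,2-dimethyl-6-methylidene-6H-1,3-dioxin-4-yl)oxy]trimethylsilane, via lithium dienolate 23 (not isolated)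
Conditions: LiN(iPr)2, THF, −78 °C; then TMSCl, −78 °C to rt; distillation
Reagents that add atoms: chlorotrimethylsilane C[Si](C)(C)Cl
Why: Kinetic gamma-deprotonation of the dioxinone and O-silylation of the dienolate is the standard preparation of this silyl dienol ether.

**Step 14**
Reactants: 21 keto aldehyde; 24 silyl dienol ether
Product: 25 (3S,4R)-8-(tert-butyldimethylsilyloxy)-4-[2-(2,2-dimethyl-4-oxo-4H-1,3-dioxin-6-yl)-1-hydroxyethyl]-3-phenyl-3-(triethylsilyloxy)-3,4-dihydronaphthalen-1(2H)-one (carbinol epimers)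
Conditions: BF3·OEt2, CH2Cl2, −78 °C; aq. pH 7 buffer
Reagents that add atoms: none
Why: In this vinylogous Mukaiyama aldol addition the gamma-carbon of 24 attacks the BF3-activated aldehyde, which is far more electrophilic than the aryl ketone at C1, and the new carbinol centre is formed without control because step 15 erases it.

**Step 15**
Reactants: 25 aldol adduct
Product: 26 (3S,4S)-8-(tert-butyldimethylsilyloxy)-4-[(2,2-dimethyl-4-oxo-4H-1,3-dioxin-6-yl)acetyl]-3-phenyl-3-(triethylsilyloxy)-3,4-dihydronaphthalen-1(2H)-one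
Conditions: Dess–Martin periodinane, CH2Cl2, 0 °C to rt
Reagents that add atoms: none
Why: Dess–Martin oxidation of delta-hydroxy dioxinones to keto dioxinones is routine, and it is neutral enough to spare the beta-silyloxy ketone and the C4 stereocentre, whose wanted configuration is also the one expected to be favoured at equilibrium.

**Step 16**
Reactants: 26 keto dioxinone
Product: 28 (3S,4R)-8-(tert-butyldimethylsilyloxy)-4-(4-hydroxy-2-oxo-2H-pyran-6-yl)-3-phenyl-3-(triethylsilyloxy)-3,4-dihydronaphthalen-1(2H)-one, via acylketene 27 (not isolated)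
Conditions: toluene (0.01 M), 110 °C
Reagents that add atoms: none
Why: Thermal retro-[4+2] loss of acetone from the dioxinone gives acylketene 27, whose ketene carbon is captured by the enol oxygen of the C6' ketone, the established reagent-free closure to 6-substituted 4-hydroxy-2-pyrones.

**Step 17**
Reactants: 28 bis-silyl ether
Product: 29 (3S,4S)-3,8-dihydroxy-4-(4-hydroxy-2-oxo-2H-pyran-6-yl)-3-phenyl-3,4-dihydronaphthalen-1(2H)-one (target)
Conditions: HF·pyridine, pyridine, THF, 0 °C to rt
Reagents that add atoms: none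
Why: Fluoride-driven cleavage of the aryl TBS and tertiary TES ethers in a pyridine-buffered medium breaks only Si–O bonds, so C3 and C4 are untouched, and it avoids both the strong base and the strong acid that would dehydrate the beta-hydroxy ketone.

**Compound list**
1 | 2-(trimethylsilyl)phenyl trifluoromethanesulfonate | C[Si](C)(C)c1ccccc1OS(=O)(=O)C(F)(F)F | starting material
2 | 6,6-dimethylfulvene | CC(C)=C1C=CC=C1 | starting material
3 | benzyne | C1=CC#CC=C1 | intermediate
4 | meso-(1R,4S)-9-(propan-2-ylidene)-1,4-dihydro-1,4-methanonaphthalene | [C@@H]12C=C[C@@H](C1=C(C)C)c1ccccc12 | intermediate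
5 | (1R,3R,4S)-3-exo-(pinacolboryl)-9-(propan-2-ylidene)-1,2,3,4-tetrahydro-1,4-methanonaphthalene | [C@@H]12C[C@@H](B3OC(C)(C)C(C)(C)O3)[C@@H](C1=C(C)C)c1ccccc12 | intermediate
6 | (1R,3R,4S)-9-(propan-2-ylidene)-1,2,3,4-tetrahydro-1,4-methanonaphthalen-3-exo-ol | [C@@H]12C[C@@H](O)[C@@H](C1=C(C)C)c1ccccc12 | intermediate
7 | (1R,4S)-9-(propan-2-ylidene)-1,4-dihydro-1,4-methanonaphthalen-3(2H)-one | [C@@H]12CC(=O)[C@@H](C1=C(C)C)c1ccccc12 | intermediate
8 | phenyllithium | [Li]c1ccccc1 | starting material
9 | lithium (1R,3S,4S)-3-exo-phenyl-9-(propan-2-ylidene)-1,2,3,4-tetrahydro-1,4-methanonaphthalen-3-endo-olate | [C@@H]12C[C@@]([O-])(c3ccccc3)[C@@H](C1=C(C)C)c1ccccc12.[Li+] | intermediate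
10 | (1R,3S,4S)-3-exo-phenyl-9-(propan-2-ylidene)-3-endo-(triethylsilyloxy)-1,2,3,4-tetrahydro-1,4-methanonaphthalene | [C@@H]12C[C@@](O[Si](CC)(CC)CC)(c3ccccc3)[C@@H](C1=C(C)C)c1ccccc12 | intermediate
11 | primary ozonide of 10 (spiro 1,2,3-trioxolane at C9; C9 configuration not defined) | [C@@H]12C[C@@](O[Si](CC)(CC)CC)(c3ccccc3)[C@@H](C13OOOC3(C)C)c1ccccc12 | intermediate
12 | (1S,3S,4S)-3-exo-phenyl-3-endo-(triethylsilyloxy)-1,2,3,4-tetrahydro-1,4-methanonaphthalen-9-one | [C@@H]12C[C@@](O[Si](CC)(CC)CC)(c3ccccc3)[C@@H](C1=O)c1ccccc12 | intermediate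
13 | Criegee adduct of 12 (C9 hydroxy 3-chloroperoxybenzoate; C9 configuration not defined) | [C@@H]12C[C@@](O[Si](CC)(CC)CC)(c3ccccc3)[C@@H](C1(O)OOC(=O)c1cccc(Cl)c1)c1ccccc12 | intermediate
14 | (1S,3S,4S)-3-phenyl-3-(triethylsilyloxy)-1,2,3,4-tetrahydro-1,4-(epoxymethano)naphthalen-10-one | [C@@H]12C[C@@](O[Si](CC)(CC)CC)(c3ccccc3)[C@@H](C(=O)O1)c1ccccc12 | intermediate
15 | methyl (1S,3S,4S)-1-hydroxy-3-phenyl-3-(triethylsilyloxy)-1,2,3,4-tetrahydronaphthalene-4-carboxylate | O[C@H]1C[C@@](O[Si](CC)(CC)CC)(c2ccccc2)[C@@H](C(=O)OC)c2ccccc21 | intermediate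
16 | C1 diethylhydrosilyl ether of 15 | CC[SiH](CC)O[C@H]1C[C@@](O[Si](CC)(CC)CC)(c2ccccc2)[C@@H](C(=O)OC)c2ccccc21 | intermediate
17 | peri-fused 2,2-diethylbenzoxasilole (C1–O–SiEt2–C8) of the (1S,3S,4S) ester | CC[Si]1(CC)O[C@H]2C[C@@](O[Si](CC)(CC)CC)(c3ccccc3)[C@@H](C(=O)OC)c3cccc1c32 | intermediate
18 | methyl (1S,3S,4S)-1,8-dihydroxy-3-phenyl-3-(triethylsilyloxy)-1,2,3,4-tetrahydronaphthalene-4-carboxylate | O[C@H]1C[C@@](O[Si](CC)(CC)CC)(c2ccccc2)[C@@H](C(=O)OC)c2cccc(O)c21 | intermediate
19 | methyl (1S,3S,4S)-8-(tert-butyldimethylsilyloxy)-1-hydroxy-3-phenyl-3-(triethylsilyloxy)-1,2,3,4-tetrahydronaphthalene-4-carboxylate | O[C@H]1C[C@@](O[Si](CC)(CC)CC)(c2ccccc2)[C@@H](C(=O)OC)c2cccc(O[Si](C)(C)C(C)(C)C)c21 | intermediate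
20 | (1S,3S,4R)-8-(tert-butyldimethylsilyloxy)-4-(hydroxymethyl)-3-phenyl-3-(triethylsilyloxy)-1,2,3,4-tetrahydronaphthalen-1-ol | O[C@H]1C[C@@](O[Si](CC)(CC)CC)(c2ccccc2)[C@@H](CO)c2cccc(O[Si](C)(C)C(C)(C)C)c21 | intermediate
21 | (3S,4S)-8-(tert-butyldimethylsilyloxy)-1-oxo-3-phenyl-3-(triethylsilyloxy)-1,2,3,4-tetrahydronaphthalene-4-carbaldehyde | O=C1C[C@@](O[Si](CC)(CC)CC)(c2ccccc2)[C@@H](C=O)c2cccc(O[Si](C)(C)C(C)(C)C)c21 | intermediate
22 | 2,2,6-trimethyl-4H-1,3-dioxin-4-one | CC1=CC(=O)OC(C)(C)O1 | starting material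
23 | lithium dienolate of 22 | [Li+].C=C1C=C([O-])OC(C)(C)O1 | intermediate
24 | [(2,2-dimethyl-6-methylidene-6H-1,3-dioxin-4-yl)oxy]trimethylsilane | C=C1C=C(O[Si](C)(C)C)OC(C)(C)O1 | intermediate
25 | (3S,4R)-8-(tert-butyldimethylsilyloxy)-4-[2-(2,2-dimethyl-4-oxo-4H-1,3-dioxin-6-yl)-1-hydroxyethyl]-3-phenyl-3-(triethylsilyloxy)-3,4-dihydronaphthalen-1(2H)-one (carbinol epimers) | O=C1C[C@@](O[Si](CC)(CC)CC)(c2ccccc2)[C@@H](C(O)CC2=CC(=O)OC(C)(C)O2)c2cccc(O[Si](C)(C)C(C)(C)C)c21 | intermediate
26 | (3S,4S)-8-(tert-butyldimethylsilyloxy)-4-[(2,2-dimethyl-4-oxo-4H-1,3-dioxin-6-yl)acetyl]-3-phenyl-3-(triethylsilyloxy)-3,4-dihydronaphthalen-1(2H)-one | O=C1C[C@@](O[Si](CC)(CC)CC)(c2ccccc2)[C@@H](C(=O)CC2=CC(=O)OC(C)(C)O2)c2cccc(O[Si](C)(C)C(C)(C)C)c21 | intermediate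
27 | acylketene from 26 (C4–CO–CH2–CO–CH=C=O) | O=C1C[C@@](O[Si](CC)(CC)CC)(c2ccccc2)[C@@H](C(=O)CC(=O)C=C=O)c2cccc(O[Si](C)(C)C(C)(C)C)c21 | intermediate
28 | (3S,4R)-8-(tert-butyldimethylsilyloxy)-4-(4-hydroxy-2-oxo-2H-pyran-6-yl)-3-phenyl-3-(triethylsilyloxy)-3,4-dihydronaphthalen-1(2H)-one | O=C1C[C@@](O[Si](CC)(CC)CC)(c2ccccc2)[C@@H](c2cc(O)cc(=O)o2)c2cccc(O[Si](C)(C)C(C)(C)C)c21 | intermediate
29 | (3S,4S)-3,8-dihydroxy-4-(4-hydroxy-2-oxo-2H-pyran-6-yl)-3-phenyl-3,4-dihydronaphthalen-1(2H)-one | O=C1C[C@@](O)(c2ccccc2)[C@@H](c2cc(O)cc(=O)o2)c2cccc(O)c21 | target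

**Step count**
- Total: 17 steps.
- Longest linear sequence: 16 steps (steps 1–12 and 14–17, from 1).

**Steps most likely to fail**

First, step 6. Regiocontrol may erode through competing migration of C4. A silyloxy group is only a weak acceptor, and steric compression around C4 can favour its shift.

The fallback sets out from lithium alkoxide 9 and returns at 14. It strengthens the electronic bias in the substrate itself.
- The cold alkoxide is quenched with chloroacetic anhydride instead of TESOTf to give the tertiary chloroacetate F1.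
- Ozonolysis as in step 5 gives the chloroacetoxy bridge ketone F2, whose electron-poor acyloxy group deactivates C4 much more strongly.
- mCPBA should then give the chloroacetoxy lactone F3. C4 is a bridgehead in F3, so elimination of the ester is not possible.
- Thiourea and NaHCO3 in EtOH/THF remove the chloroacetyl group by S-alkylation and cyclisation, without opening the lactone, and give the hydroxy lactone F4.
- TESOTf/2,6-lutidine converts F4 into 14.

Second, step 12. In the keto aldehyde the C3 silyloxy group is beta to two carbonyl groups. Loss of triethylsilanol followed by aromatisation of ring B may therefore occur. Half-oxidised material may also be held back as a bridged lactol.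

The fallback sets out from 19 and returns at 26. It extends the chain before C1 is oxidised.
- TESOTf/2,6-lutidine masks the C1 alcohol and gives the C1 triethylsilyl ether ester F5.
- iBu2AlH at −78 °C stops at the C1-silylated aldehyde F6. It cannot form a lactol and has only one carbonyl group next to C3.
- The vinylogous Mukaiyama aldol addition of 24 (BF3·OEt2, −78 °C) gives the C1-silylated aldol adduct F7.
- PPTS in MeOH/CH2Cl2 at 0 °C removes the secondary silyl ether in preference to the tertiary TES and the aryl TBS groups, giving the C1,C6' diol F8.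
- Excess Dess–Martin periodinane oxidises both carbinols at once to 26.

Third, step 8. The C–Si bond-forming reductive elimination may be slow because the five-membered ring is fused across the peri positions. The neighbouring ester may also slow the catalyst.

The fallback sets out from hydrosilyl ether 16 and returns at 18. It replaces ring closure by intermolecular boryl transfer.
- 16 is treated with B2pin2, [Ir(cod)OMe]2 and 4,4'-di-tert-butyl-2,2'-bipyridine in THF at 80 °C. The Si–H group anchors iridium, and C8–H is borylated to the C8 pinacolboronate hydrosilyl ether F9.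
- H2O2/KHCO3 in THF/MeOH oxidises the C–B bond and hydrolyses the silyl ether to give 18.

**Further compounds**
F1 | step 6 | (1R,3S,4S)-3-exo-phenyl-9-(propan-2-ylidene)-1,2,3,4-tetrahydro-1,4-methanonaphthalen-3-endo-yl chloroacetate | [C@@H]12C[C@@](OC(=O)CCl)(c3ccccc3)[C@@H](C1=C(C)C)c1ccccc12
F2 | step 6 | (1S,3S,4S)-9-oxo-3-exo-phenyl-1,2,3,4-tetrahydro-1,4-methanonaphthalen-3-endo-yl chloroacetate | [C@@H]12C[C@@](OC(=O)CCl)(c3ccccc3)[C@@H](C1=O)c1ccccc12
F3 | step 6 | (1S,3S,4S)-10-oxo-3-phenyl-1,2,3,4-tetrahydro-1,4-(epoxymethano)naphthalen-3-yl chloroacetate | [C@@H]12C[C@@](OC(=O)CCl)(c3ccccc3)[C@@H](C(=O)O1)c1ccccc12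
F4 | step 6 | (1S,3S,4S)-3-hydroxy-3-phenyl-1,2,3,4-tetrahydro-1,4-(epoxymethano)naphthalen-10-one | [C@@H]12C[C@@](O)(c3ccccc3)[C@@H](C(=O)O1)c1ccccc12
F5 | step 12 | methyl (1S,3S,4S)-8-(tert-butyldimethylsilyloxy)-3-phenyl-1,3-bis(triethylsilyloxy)-1,2,3,4-tetrahydronaphthalene-4-carboxylate | CC[Si](CC)(CC)O[C@H]1C[C@@](O[Si](CC)(CC)CC)(c2ccccc2)[C@@H](C(=O)OC)c2cccc(O[Si](C)(C)C(C)(C)C)c21
F6 | step 12 | (1S,3S,4S)-8-(tert-butyldimethylsilyloxy)-3-phenyl-1,3-bis(triethylsilyloxy)-1,2,3,4-tetrahydronaphthalene-4-carbaldehyde | CC[Si](CC)(CC)O[C@H]1C[C@@](O[Si](CC)(CC)CC)(c2ccccc2)[C@@H](C=O)c2cccc(O[Si](C)(C)C(C)(C)C)c21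
F7 | step 12 | 6-{2-[(1S,3S,4R)-8-(tert-butyldimethylsilyloxy)-3-phenyl-1,3-bis(triethylsilyloxy)-1,2,3,4-tetrahydronaphthalen-4-yl]-2-hydroxyethyl}-2,2-dimethyl-4H-1,3-dioxin-4-one (carbinol epimers) | CC[Si](CC)(CC)O[C@H]1C[C@@](O[Si](CC)(CC)CC)(c2ccccc2)[C@@H](C(O)CC2=CC(=O)OC(C)(C)O2)c2cccc(O[Si](C)(C)C(C)(C)C)c21
F8 | step 12 | 6-{2-[(1S,3S,4R)-8-(tert-butyldimethylsilyloxy)-1-hydroxy-3-phenyl-3-(triethylsilyloxy)-1,2,3,4-tetrahydronaphthalen-4-yl]-2-hydroxyethyl}-2,2-dimethyl-4H-1,3-dioxin-4-one (carbinol epimers) | O[C@H]1C[C@@](O[Si](CC)(CC)CC)(c2ccccc2)[C@@H](C(O)CC2=CC(=O)OC(C)(C)O2)c2cccc(O[Si](C)(C)C(C)(C)C)c21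
F9 | step 8 | methyl (1S,3S,4S)-1-(diethylsilyloxy)-3-phenyl-8-(pinacolboryl)-3-(triethylsilyloxy)-1,2,3,4-tetrahydronaphthalene-4-carboxylate | CC[SiH](CC)O[C@H]1C[C@@](O[Si](CC)(CC)CC)(c2ccccc2)[C@@H](C(=O)OC)c2cccc(B3OC(C)(C)C(C)(C)O3)c21
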